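(All runs were generated by integration with made-up constants; the scatter is artificial.)

We decide to count X rather than fit rates, and two chemists count it differently.

| setting | dusk | noon | Monday's | Thursday's | Wednesday's |
|---|---|---|---|---|---|
| Q | 0.046 M | 0.046 M | 0.046 M | 0.046 M | 0.046 M |
| X | 0.054 M | 0.17 M | 0.0690 M | 0.138 M | 0.0460 M |
| Z | 0.023 M | 0.023 M | 0.0230 M | 0.0230 M | 0.0230 M |
| remark | run made earlier | run made earlier |  |  |  |
| time |  |  | 5.0 min | 5.0 min | 5.0 min |

| run | time / min | J / % |
|---|---|---|
| dusk | 1.00 | 20 |
| dusk | 2.00 | 19 |
| dusk | 3.00 | 20 |
| dusk | 4.00 | 24 |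
| dusk | 5.00 | 25 |
| noon | 0.417 | 65 |
| noon | 1.33 | 81 |
| noon | 2.50 | 83 |
| noon | 4.00 | 83 |
| noon | 5.00 | 83 |

(standard deviation of a reading: 2 percentage points)

- percentages count the Q that a species holds: one L counts as two
- steps under discussion: D + X -> Z + J; J <-> E; Q + D -> L; Q + X -> Z + D

* which of these holds the largest part of the Q at the end of Monday's (Q / J / D)
* which of these holds the largest part of the Q at the end of Thursday's (Q / J / D)
* which of these holds the largest part of the Q at the end of Wednesday's (Q / J / D)
* amount of J at the end of Monday's, in percent of the Q charged

Both treat J ⇌ E as being at equilibrium, since noon reads 83% of J at 2.50 min and still 83% at 5.00 min. They take that reading, 83.0%, as the part of J + E that is J. Both also count X: a D holds one, a J or E holds two, and an L holds one for its two Q. With free Q and X at nil, J + E therefore equals s + 0.5 L, in shares of the Q charged. Monday's has s = 0.500, where s is the spare X, c_X/c_Q minus one, the X per Q beyond the first exchange.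

The first chemist sets L aside, pointing to noon's flat readings. Monday's then holds more in D, 50.0%, than in J, 41.5%.

The second chemist, who made the forecast, answers from dusk. There s = 0.174 promises J at 14.4%, but the last reading is higher, 25%, a gap of 11 percentage points against a scatter of 2 points. The balance then reads L at dusk as about 25.5%. For Monday's, with more X, the forecast takes L at 15 to 20 percent, and it gives J for Monday's, J for Thursday's and D for Wednesday's, with J at 46%: “J leads, though a small L would narrow this”.

The flask gives J for Monday's, with J at 46.8% and D at 32.2%, then J for Thursday's and D for Wednesday's.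

D + X → Z + J (k = 0.580 /M/s); J ⇌ E (K = 0.170, k = 0.0200 /s); Q + D → L (k = 0.590 /M/s); Q + X → Z + D (k = 4.70 /M/s) In Monday's, Q stands at 0%, X at 1.22% of its charge and L at 13.1%, so s + 0.5 L, less the X still free counted per Q charged, comes to 54.7%, while J and E hold 54.7%. The neighbour with 0.12 M of X has s = 1.61, more than the one further X that each Q can take. Q is its limiting reagent, with 0% left and X at 27% of its charge. This is the first chemist's ground: with L aside, J is 83.0%, and this neighbour gives 80.5% with L at 5.60%.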